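**Retrosynthetic overview**

1. Feature: ring B (C5, C6–OAc, C7–iPr, C8–O‑angeloyl, C9H2, C10(Me)=C1) carries its methyl‑bearing alkene C1=C10 one CH2 (C9) away from the oxygenated C6–C7–C8 unit and is fused to ring A (C1–C5, carbinol C4) through C1 and C5. A methyl alkyne (C1≡C10), an (E)‑alkene (C5=C6) and a silyloxy cyclopropane (C7, C8, C9), held together by the tether C2–C4, therefore map onto both rings.
2. Key disconnection: 22 ⇒ 21. The rhodium (5+2) opens C7–C9, forms C1–C5 and C9–C10, and closes rings A and B together; no ring of the target exists before it.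
3. 21 ⇒ aldehyde 12 + sulfone 20 (C5=C6, Julia–Kocienski). 12 comes from geraniol (C4 by Sharpless epoxidation, prenyl end turned into the methyl alkyne); 20 comes from ethyl isovalerate and ethyl formate (cis‑silyloxy cyclopropane by asymmetric Simmons–Smith).
4. After the key step: the 8α‑hydroxyl directs epoxidation of C6=C7, a Wharton transposition moves the oxygen to C6 (α) and the alkene to C7=C8, and hydroboration then sets H‑7 and the 8β‑hydroxyl; the acetate and the angelate are put on in between.

Key step: step 15

Convention: guaiane numbering; α is the face of the bicycle that carries H‑5 (target: 4α‑OH, 6α‑OAc, 7α‑isopropyl, 8β‑angeloyloxy; 4S,5R,6R,7R,8S).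

Remark on the chemistry: the (5+2) step is suprafacial on the five‑carbon unit. With an (E)‑alkene, a silyloxy group that is cis to the vinyl group on the cyclopropane must therefore come out cis to H‑5 (8α). The cis arrangement is kept because it secures C7–C9 cleavage, and the (1R,2S) cyclopropane is chosen so that C5 comes out as in the target. The 8α‑oxygen is then relayed to C6, and O‑8β and H‑7β are brought in together by hydroboration.

Assumption: silylation of the chelated sodium enolate in step 9 is taken to give mainly the Z enol ether; a minor E isomer would be removed by chromatography at that stage.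

**Route**

Step 1
Reactants: 1 geraniol
Product: 2 (2S,3S)-2,3-epoxygeraniol
Conditions: Ti(OiPr)4 (5 mol %), L-(+)-diethyl tartrate (6 mol %), t-BuOOH, 4 Å MS, CH2Cl2, −20 °C
Reagents that add atoms: tert-butyl hydroperoxide, CC(C)(C)OO
Why: Sharpless asymmetric epoxidation, in which the titanium L-(+)-tartrate complex delivers oxygen to one face of the allylic 2,3-alkene only (the 6,7-alkene is not touched) and so sets the future C4 as S.

Step 2
Reactants: 2 (2S,3S)-2,3-epoxygeraniol
Product: 3 (2R,3S)-2,3-epoxy-1-iodo-3,7-dimethyloct-6-ene (both C–O centres unchanged)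
Conditions: PPh3, I2, imidazole, CH2Cl2, 0 °C
Reagents that add atoms: iodine, II
Why: Appel-type iodination of the primary alcohol by SN2 at CH2, which leaves both epoxide carbons untouched.

Step 3
Reactants: 3 epoxy iodide
Product: 4 (S)-linalool
Conditions: Zn dust, AcOH (1.1 equiv), EtOH, 60 °C
Reagents that add atoms: none
Why: Reductive elimination of a 2,3-epoxy iodide, in which zinc inserts into the C–I bond and the organozinc opens the epoxide by β-elimination, giving the tertiary allylic alcohol with its C–O stereocentre untouched.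

Step 4
Reactants: 4 (S)-linalool
Product: 5 (S)-linalool tert-butyldimethylsilyl ether
Conditions: TBSOTf, 2,6-lutidine, CH2Cl2, −78 → 0 °C
Reagents that add atoms: tert-butyldimethylsilyl triflate, CC(C)(C)[Si](C)(C)OS(=O)(=O)C(F)(F)F
Why: Silylation of a hindered tertiary alcohol needs the silyl triflate with a non-nucleophilic base and should proceed without ionisation of the allylic C–O bond.

Step 5
Reactants: 5 (S)-linalool tert-butyldimethylsilyl ether
Product: 7 (4S)-4-(tert-butyldimethylsilyloxy)-4-methylhex-5-enal, via ozonide 6 (not isolated)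
Conditions: O3 (1.0 equiv, titrated), CH2Cl2, −78 °C; then PPh3, −78 °C → rt
Reagents that add atoms: ozone, [O-][O+]=O
Why: Ozonolysis with reductive work-up, selective because the electron-rich trisubstituted alkene reacts far faster than the vinyl group, which is also shielded by the neighbouring quaternary silyloxy carbon.

Step 6
Reactants: 7 (4S)-4-(tert-butyldimethylsilyloxy)-4-methylhex-5-enal
Product: 8 (3S)-7,7-dibromo-3-(tert-butyldimethylsilyloxy)-3-methylhepta-1,6-diene
Conditions: CBr4, PPh3, CH2Cl2, 0 °C
Reagents that add atoms: carbon tetrabromide, BrC(Br)(Br)Br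
Why: First stage of the Corey–Fuchs reaction, a Wittig-type dibromomethylenation of the unhindered aldehyde.

Step 7
Reactants: 8 dibromo-olefin
Product: 10 (3S)-3-(tert-butyldimethylsilyloxy)-3-methyloct-1-en-6-yne, via lithium acetylide 9 (not isolated)
Conditions: n-BuLi (2.1 equiv), THF, −78 → 0 °C; then MeI, −78 °C → rt
Reagents that add atoms: iodomethane, CI
Why: Second stage of the Corey–Fuchs reaction (Br/Li exchange, 1,2-shift to the lithium acetylide) followed by C-methylation, which gives the methyl alkyne C1≡C10 directly.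

Step 8
Reactants: 10 (3S)-3-(tert-butyldimethylsilyloxy)-3-methyloct-1-en-6-yne
Product: 12 (2S)-2-(tert-butyldimethylsilyloxy)-2-methylhept-5-ynal, via ozonide 11 (not isolated)
Conditions: O3, CH2Cl2, −78 °C; then PPh3, −78 °C → rt
Reagents that add atoms: ozone, [O-][O+]=O
Why: Ozonolysis of the only alkene, which reacts much faster than the internal alkyne, unmasks C5 as a non-enolisable α-silyloxy aldehyde.

Step 9
Reactants: 13 ethyl isovalerate; 14 ethyl formate
Product: 16 ethyl (2Z)-2-[(tert-butyldimethylsilyloxy)methylidene]-3-methylbutanoate, via sodium enolate 15 (not isolated)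
Conditions: NaH (2.0 equiv), EtOH (cat.), THF, 0 °C → rt; then TBSCl (2.2 equiv), 0 °C → rt
Reagents that add atoms: tert-butyldimethylsilyl chloride, CC(C)(C)[Si](C)(C)Cl
Why: Claisen formylation of the ester followed by O-silylation of the U-shaped sodium chelate, which places the silyloxy group cis to the ester (Z) and so prepares the cis cyclopropane.

Step 10
Reactants: 16 Z silyl enol ether ester
Product: 17 (2Z)-3-(tert-butyldimethylsilyloxy)-2-isopropylprop-2-en-1-ol
Conditions: (i-Bu)2AlH (2.2 equiv), CH2Cl2, −78 °C; aq. KNaC4H4O6 work-up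
Reagents that add atoms: none
Why: 1,2-Reduction of the β-silyloxy acrylate by the aluminium hydride gives the allylic alcohol with the enol ether geometry retained.

Step 11
Reactants: 17 Z allylic alcohol
Product: 18 [(1S,2R)-2-(tert-butyldimethylsilyloxy)-1-isopropylcyclopropyl]methanol (silyloxy cis to CH2OH)
Conditions: Et2Zn, CH2I2, DME, (4R,5R)-2-butyl-N,N,N′,N′-tetramethyl-1,3,2-dioxaborolane-4,5-dicarboxamide (1.2 equiv), CH2Cl2, −10 °C → rt
Reagents that add atoms: diiodomethane, ICI
Why: Asymmetric Simmons–Smith cyclopropanation of an allylic alcohol, in which the zinc alkoxide bound to the chiral dioxaborolane delivers CH2 to one alkene face by stereospecific syn addition; this sets C7 and C8 and keeps the silyloxy group cis to CH2OH (the enantiomeric controller would be used if the sense of induction on this enol ether proves opposite).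

Step 12
Reactants: 18 cyclopropylmethanol
Product: 19 5-({[(1R,2R)-2-(tert-butyldimethylsilyloxy)-1-isopropylcyclopropyl]methyl}sulfanyl)-1-phenyl-1H-tetrazole
Conditions: 1-phenyl-1H-tetrazole-5-thiol, PPh3, DIAD, THF, 0 °C → rt
Reagents that add atoms: 1-phenyl-1H-tetrazole-5-thiol, Sc1nnnn1-c1ccccc1
Why: Mitsunobu thioetherification by SN2 at the primary cyclopropylcarbinyl carbon under neutral conditions, so the silyloxycyclopropane and its two stereocentres are not touched.

Step 13
Reactants: 19 tetrazolyl sulfide
Product: 20 5-({[(1R,2R)-2-(tert-butyldimethylsilyloxy)-1-isopropylcyclopropyl]methyl}sulfonyl)-1-phenyl-1H-tetrazole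
Conditions: (NH4)6Mo7O24·4H2O (10 mol %), 30 % H2O2, EtOH, 0 °C → rt
Reagents that add atoms: hydrogen peroxide, OO
Why: Molybdate-catalysed peroxide oxidation of the sulfide to the sulfone, mild enough for the silyl ether and the cyclopropane.

Step 14
Reactants: 20 tetrazolyl sulfone; 12 (2S)-2-(tert-butyldimethylsilyloxy)-2-methylhept-5-ynal
Product: 21 (E)-ynyl vinylcyclopropane, tert-butyl({(1R,2S)-2-[(1E,3S)-3-(tert-butyldimethylsilyloxy)-3-methyloct-1-en-6-yn-1-yl]-2-isopropylcyclopropyl}oxy)dimethylsilane (silyloxy cis to the alkenyl group)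
Conditions: KN(SiMe3)2 (1.1 equiv) added to 20 + 12, DME, −60 °C → rt
Reagents that add atoms: none
Why: Julia–Kocienski olefination (addition, Smiles rearrangement, loss of SO2 and tetrazolone), which should give the E alkene between the two quaternary carbons; the aldehyde cannot enolise and no stereocentre is formed.

Step 15
Reactants: 21 (E)-ynyl vinylcyclopropane
Product: 22 4α,8α-bis(tert-butyldimethylsilyloxy)-5αH-guaia-1(10),6-diene
Conditions: [Rh(CO)2Cl]2 (5 mol %), toluene (0.02 M), 80 °C
Reagents that add atoms: none
Why: Monovalent rhodium binds the C5=C6 alkene and inserts into the cyclopropane bond C7–C9 that lies over the same alkene face, giving a trivalent rhodacycle (σ-bond to C9, π-allyl over C5–C7); the tethered alkyne then inserts (C1–C5) and reductive elimination forms C9–C10, the closest known reaction type being the rhodium-catalysed intramolecular (5+2) cycloaddition of alkyne-tethered vinylcyclopropanes that carry a substituent on the cyclopropane. Ring A is closed by the C1–C5 bond (5-exo with respect to the tether C2–C4) and ring B by the C9–C10 bond, as a cyclohepta-1,4-diene in which the alkyne survives as C1=C10 with its methyl on C10 and the new alkene is C6=C7. The only new stereocentre, C5, is set by the cyclopropane: both new bonds form on the alkene face syn to the breaking C7–C9 bond, so with the (E)-alkene (C4 outside, H-5 inside) the oxygen that was cis to the vinyl group comes out cis to H-5, the (1R,2S) cyclopropane gives C5 as in the target, C4 is a spectator and C8 is carried through unchanged. The step needs cleavage of C7–C9 and not of C7–C8: insertion into C7–C8 would force the cis silyloxy group into the inside position next to the metal and give a secondary α-silyloxyalkyl rhodium, whereas C7–C9 cleavage gives a primary alkyl rhodium with the silyloxy group pseudoaxial and clear of the C7 isopropyl group.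

Step 16
Reactants: 22 bis-silyl ether
Product: 23 4α-(tert-butyldimethylsilyloxy)-5αH-guaia-1(10),6-dien-8α-ol
Conditions: Bu4NF (1.2 equiv), THF, 0 °C
Reagents that add atoms: none
Why: Fluoride desilylation, selective because the secondary allylic silyl ether at C8 is cleaved far faster than the tertiary silyl ether at C4.

Step 17
Reactants: 23 allylic alcohol
Product: 24 6α,7α-epoxy-4α-(tert-butyldimethylsilyloxy)guai-1(10)-en-8α-ol
Conditions: VO(acac)2 (5 mol %), t-BuOOH (1.3 equiv), CH2Cl2, 0 °C → rt
Reagents that add atoms: tert-butyl hydroperoxide, CC(C)(C)OO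
Why: Hydroxyl-directed vanadium-catalysed epoxidation, in which the pseudoaxial 8α-hydroxyl delivers oxygen syn to the allylic C6=C7 bond of the seven-membered ring (setting C6–O as α) much faster than to the merely homoallylic C1=C10 bond.

Step 18
Reactants: 24 epoxy alcohol
Product: 25 6α,7α-epoxy-4α-(tert-butyldimethylsilyloxy)guai-1(10)-en-8-one
Conditions: Dess–Martin periodinane, NaHCO3, CH2Cl2, 0 °C → rt
Reagents that add atoms: none
Why: Buffered Dess–Martin oxidation of the secondary alcohol gives the α,β-epoxy ketone without opening the epoxide; C7 is quaternary and cannot epimerise.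

Step 19
Reactants: 25 epoxy ketone
Product: 27 4α-(tert-butyldimethylsilyloxy)guaia-1(10),7-dien-6α-ol, via epoxy hydrazone 26 (not isolated)
Conditions: N2H4·H2O (3 equiv), AcOH (0.5 equiv), MeOH, 0 °C → rt
Reagents that add atoms: none
Why: Wharton transposition, in which the hydrazone opens the epoxide at C7 and loses N2 to give the C7=C8 alkene while the C6–O bond, and with it the α configuration at C6, is never broken.

Step 20
Reactants: 27 allylic alcohol
Product: 28 6α-acetoxy-4α-(tert-butyldimethylsilyloxy)guaia-1(10),7-diene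
Conditions: Ac2O, pyridine, DMAP (cat.), CH2Cl2, 0 °C → rt
Reagents that add atoms: acetic anhydride, CC(=O)OC(C)=O
Why: DMAP-catalysed acetylation of the only free hydroxyl, with retention at C6.

Step 21
Reactants: 28 allylic acetate
Product: 30 6α-acetoxy-4α-(tert-butyldimethylsilyloxy)-7βH-guai-1(10)-en-8β-ol, via alkylborane 29 (not isolated)
Conditions: BH3·THF (1.5 equiv), THF, 0 °C; then NaBO3·4H2O, THF/H2O, rt
Reagents that add atoms: sodium perborate tetrahydrate, [Na+].[O-]OB=O.O.O.O.O
Why: Hydroboration–oxidation of the trisubstituted C7=C8 bond (the tetrasubstituted C1=C10 bond reacts much more slowly), with boron at the less substituted C8 and syn addition from the β face, anti to the allylic 6α-acetate that A(1,2) strain with the C7 isopropyl group keeps pseudoaxial; H-7 and O-8 therefore both arrive β, and the mild perborate oxidation proceeds with retention and should spare the acetate.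

Step 22
Reactants: 30 secondary alcohol
Product: 31 6α-acetoxy-8β-angeloyloxy-4α-(tert-butyldimethylsilyloxy)guai-1(10)-ene
Conditions: angelic acid, 2,4,6-trichlorobenzoyl chloride, Et3N, toluene, rt; then 30, toluene, 80 °C
Reagents that add atoms: angelic acid, C/C=C(/C)C(=O)O
Why: Yamaguchi-type esterification through the mixed anhydride, run without a nucleophilic catalyst so that the Z geometry of the angelate is not isomerised to the tiglate; the hindered hydroxyl at C8 is acylated with retention.

Step 23
Reactants: 31 silyl ether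
Product: 32 target, 6α-acetoxy-8β-angeloyloxyguai-1(10)-en-4α-ol (4S,5R,6R,7R,8S)
Conditions: HF·pyridine, pyridine, THF, 0 °C → rt
Reagents that add atoms: none
Why: Acidic fluoride cleaves the tertiary silyl ether without touching the two esters or inducing acyl migration.

**Compound list**

1 | geraniol | CC(C)=CCC/C(C)=C/CO | starting material
2 | (2S,3S)-2,3-epoxygeraniol | CC(C)=CCC[C@]1(C)O[C@H]1CO | intermediate
3 | (2R,3S)-2,3-epoxy-1-iodo-3,7-dimethyloct-6-ene | CC(C)=CCC[C@]1(C)O[C@H]1CI | intermediate
4 | (S)-linalool | CC(C)=CCC[C@](C)(O)C=C | intermediate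
5 | (S)-linalool tert-butyldimethylsilyl ether | CC(C)=CCC[C@](C)(O[Si](C)(C)C(C)(C)C)C=C | intermediate
6 | ozonide of 5 at the 6,7-alkene | CC1(C)OOC(CC[C@](C)(O[Si](C)(C)C(C)(C)C)C=C)O1 | intermediate
7 | (4S)-4-(tert-butyldimethylsilyloxy)-4-methylhex-5-enal | O=CCC[C@](C)(O[Si](C)(C)C(C)(C)C)C=C | intermediate
8 | (3S)-7,7-dibromo-3-(tert-butyldimethylsilyloxy)-3-methylhepta-1,6-diene | BrC(Br)=CCC[C@](C)(O[Si](C)(C)C(C)(C)C)C=C | intermediate
9 | lithium acetylide of (3S)-3-(tert-butyldimethylsilyloxy)-3-methylhept-1-en-6-yne | [Li]C#CCC[C@](C)(O[Si](C)(C)C(C)(C)C)C=C | intermediate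
10 | (3S)-3-(tert-butyldimethylsilyloxy)-3-methyloct-1-en-6-yne | CC#CCC[C@](C)(O[Si](C)(C)C(C)(C)C)C=C | intermediate
11 | ozonide of 10 at the vinyl group | CC#CCC[C@](C)(O[Si](C)(C)C(C)(C)C)C1OCOO1 | intermediate
12 | (2S)-2-(tert-butyldimethylsilyloxy)-2-methylhept-5-ynal | CC#CCC[C@](C)(O[Si](C)(C)C(C)(C)C)C=O | intermediate
13 | ethyl isovalerate | CCOC(=O)CC(C)C | starting material
14 | ethyl formate | CCOC=O | starting material
15 | sodium (Z)-enolate of ethyl 2-formyl-3-methylbutanoate | CCOC(=O)/C(C(C)C)=C\[O-].[Na+] | intermediate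
16 | ethyl (2Z)-2-[(tert-butyldimethylsilyloxy)methylidene]-3-methylbutanoate | CCOC(=O)/C(C(C)C)=C\O[Si](C)(C)C(C)(C)C | intermediate
17 | (2Z)-3-(tert-butyldimethylsilyloxy)-2-isopropylprop-2-en-1-ol | OC/C(C(C)C)=C\O[Si](C)(C)C(C)(C)C | intermediate
18 | [(1S,2R)-2-(tert-butyldimethylsilyloxy)-1-isopropylcyclopropyl]methanol | OC[C@@]1(C(C)C)C[C@H]1O[Si](C)(C)C(C)(C)C | intermediate
19 | 1-phenyl-1H-tetrazol-5-yl sulfide of 18 | c1ccc(cc1)-n1nnnc1SC[C@@]1(C(C)C)C[C@H]1O[Si](C)(C)C(C)(C)C | intermediate
20 | 1-phenyl-1H-tetrazol-5-yl sulfone | O=S(=O)(C[C@@]1(C(C)C)C[C@H]1O[Si](C)(C)C(C)(C)C)c1nnnn1-c1ccccc1 | intermediate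
21 | (E)-ynyl vinylcyclopropane (C4 S; cyclopropane 1R,2S; silyloxy cis to alkenyl) | CC#CCC[C@](C)(O[Si](C)(C)C(C)(C)C)/C=C/[C@@]1(C(C)C)C[C@H]1O[Si](C)(C)C(C)(C)C | intermediate
22 | 4α,8α-bis(tert-butyldimethylsilyloxy)-5αH-guaia-1(10),6-diene | CC(C)(C)[Si](C)(C)O[C@@H]1CC(C)=C2CC[C@](C)(O[Si](C)(C)C(C)(C)C)[C@H]2C=C1C(C)C | intermediate
23 | 4α-(tert-butyldimethylsilyloxy)-5αH-guaia-1(10),6-dien-8α-ol | O[C@@H]1CC(C)=C2CC[C@](C)(O[Si](C)(C)C(C)(C)C)[C@H]2C=C1C(C)C | intermediate
24 | 6α,7α-epoxy-4α-(tert-butyldimethylsilyloxy)guai-1(10)-en-8α-ol | O[C@@H]1CC(C)=C2CC[C@](C)(O[Si](C)(C)C(C)(C)C)[C@H]2[C@@H]3O[C@]13C(C)C | intermediate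
25 | 6α,7α-epoxy-4α-(tert-butyldimethylsilyloxy)guai-1(10)-en-8-one | O=C1CC(C)=C2CC[C@](C)(O[Si](C)(C)C(C)(C)C)[C@H]2[C@@H]3O[C@]13C(C)C | intermediate
26 | hydrazone of 25 | NN=C1CC(C)=C2CC[C@](C)(O[Si](C)(C)C(C)(C)C)[C@H]2[C@@H]3O[C@]13C(C)C | intermediate
27 | 4α-(tert-butyldimethylsilyloxy)guaia-1(10),7-dien-6α-ol | O[C@@H]1C(C(C)C)=CCC(C)=C2CC[C@](C)(O[Si](C)(C)C(C)(C)C)[C@@H]12 | intermediate
28 | 6α-acetoxy-4α-(tert-butyldimethylsilyloxy)guaia-1(10),7-diene | CC(=O)O[C@@H]1C(C(C)C)=CCC(C)=C2CC[C@](C)(O[Si](C)(C)C(C)(C)C)[C@@H]12 | intermediate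
29 | 8β-boryl (BH2) adduct of 28, 7βH | CC(=O)O[C@@H]1[C@H](C(C)C)[C@@H](B)CC(C)=C2CC[C@](C)(O[Si](C)(C)C(C)(C)C)[C@@H]12 | intermediate
30 | 6α-acetoxy-4α-(tert-butyldimethylsilyloxy)-7βH-guai-1(10)-en-8β-ol | CC(=O)O[C@@H]1[C@H](C(C)C)[C@@H](O)CC(C)=C2CC[C@](C)(O[Si](C)(C)C(C)(C)C)[C@@H]12 | intermediate
31 | 6α-acetoxy-8β-angeloyloxy-4α-(tert-butyldimethylsilyloxy)guai-1(10)-ene | CC(=O)O[C@@H]1[C@H](C(C)C)[C@@H](OC(=O)/C(C)=C\C)CC(C)=C2CC[C@](C)(O[Si](C)(C)C(C)(C)C)[C@@H]12 | intermediate
32 | CNP0258590.1, 6α-acetoxy-8β-angeloyloxyguai-1(10)-en-4α-ol | C/C=C(/C)C(=O)O[C@H]1CC(C)=C2CC[C@](C)(O)[C@H]2[C@H](OC(C)=O)[C@@H]1C(C)C | target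

**Step count and risks**

Total: 23 steps. Longest linear sequence: 18 steps (steps 1–8, then 14–23); the sulfone branch (steps 9–13) is 5 steps.

Steps most likely to fail:

Step 15 (the cycloaddition). What may go wrong: insertion of the metal into the silyloxy-bearing bond C7–C8, opening of the silyloxycyclopropane to a metal homoenolate before cycloaddition, or slow cyclisation because the inside H-5 and the cis silyloxy group crowd the reactive s-cis conformer. Fallback, setting out from 21 and coming back at 22: the cycloisomerisation would be run with [CpRu(MeCN)3]PF6 (10 mol %) in acetone at room temperature. This path makes the bonds in another order: alkyne and alkene first couple oxidatively to a ruthenacyclopentene (C1–C5), and only then does the cyclopropane open by migration of its unsubstituted carbon C9, so the metal never has to insert next to the silyloxy carbon. The course is again suprafacial and should give the same 22. New compounds: none F0.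

Step 14 (the olefination). What may go wrong: slow addition of the neopentyl-type sulfonyl anion to the α-quaternary aldehyde, with self-condensation of the tetrazolyl sulfone or loss of E selectivity through chelation to the α-silyloxy group. Fallback, setting out from 18 and 12 and coming back at 21: a classical three-stage Julia–Lythgoe sequence in which the adduct is trapped before it can revert. Alcohol 18 would be converted with PhSSPh and PBu3 into the phenyl sulfide F1 and oxidised ((NH4)6Mo7O24·4H2O, H2O2) to the phenyl sulfone F2. Its lithio derivative (n-BuLi, THF, −78 °C) would be added to 12 and the alkoxide acetylated in the flask with Ac2O to give the β-acetoxy sulfone F3 as a mixture of diastereomers. Reductive elimination with Na(Hg) and Na2HPO4 in MeOH/THF at −20 °C should then give the E alkene 21, whatever the configuration of F3.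

Step 19 (the transposition). What may go wrong: slow hydrazone formation at the hindered ketone, allowing enolisation toward C9 and migration of the C1=C10 alkene into conjugation, or side-paths of the alkenyl diazene. Fallback, setting out from 24 and coming back at 27: a radical fragmentation that avoids the ketone altogether. Epoxy alcohol 24 would be acylated with 1,1′-thiocarbonyldiimidazole (DMAP, ClCH2CH2Cl, 60 °C) to the imidazole-1-carbothioate F4. Treatment with Bu3SnH and AIBN in benzene at 80 °C should generate the C8 radical, which opens the epoxide at C7–O to the C7=C8 alkene and an oxygen radical at C6 that is reduced by the stannane to 27, with the C6–O bond untouched (Barton–McCombie-type radical generation).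

Further compounds
F0 | step 15 | none | none
F1 | step 14 | phenyl sulfide of 18, ({[(1R,2R)-2-(tert-butyldimethylsilyloxy)-1-isopropylcyclopropyl]methyl}sulfanyl)benzene | c1ccccc1SC[C@@]1(C(C)C)C[C@H]1O[Si](C)(C)C(C)(C)C
F2 | step 14 | phenyl sulfone, ({[(1R,2R)-2-(tert-butyldimethylsilyloxy)-1-isopropylcyclopropyl]methyl}sulfonyl)benzene | O=S(=O)(C[C@@]1(C(C)C)C[C@H]1O[Si](C)(C)C(C)(C)C)c1ccccc1
F3 | step 14 | β-acetoxy sulfone from F2 and 12 (C5 acetate, C6 phenylsulfonyl, diastereomer mixture) | CC#CCC[C@](C)(O[Si](C)(C)C(C)(C)C)C(OC(C)=O)C(S(=O)(=O)c1ccccc1)[C@@]1(C(C)C)C[C@H]1O[Si](C)(C)C(C)(C)C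
F4 | step 19 | O-(8α) imidazole-1-carbothioate of epoxy alcohol 24 | S=C(O[C@@H]1CC(C)=C2CC[C@](C)(O[Si](C)(C)C(C)(C)C)[C@H]2[C@@H]3O[C@]13C(C)C)n1ccnc1
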